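**Strategy.** Everything rests on cutting the C1–C2 bond of the tetralin. C1 is a diarylmethine between the pendant aryl ring C (oxygen para) and the fused benzo ring A (C6 methoxy para to C8a), so it can be unmasked from a diarylcarbinol as a long-lived quinone-methide-type cation, while the C2 CH2OH can start as an enolisable aldehyde. One amine-catalysed operation then forms C1–C2, closes the carbocycle (ring B) and sets C1 and C2 against the C3 carbinol already in place. The precursor is a diarylcarbinol aldehyde whose quaternary C3, from L-malic acid, is tied up as an acetonide. The oxolane half is joined afterwards through an aryllithium–lactone union and lactol reduction.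

Key step: step 16

Remarks on the chemistry:
- Read from the target SMILES, the tetralin is (1S,2S,3S) and the oxolane is (2R,3R,4S), i.e. aryl, CH2OH and arylmethyl mutually cis; both are built exactly as written.
- Ring names: A = benzo ring of the tetralin, B = its saturated ring, C = aryl on C1, D = second biaryl ring (carries Br, later the oxolane), E = oxolane, F = benzyl ring on E.
- The ring C oxygen para to C1 lies between OMe and the biaryl bond; as an ether it would be twisted out of conjugation and donate poorly. It is therefore carried as a silyl ether and freed before the key step, so that the carbinol can ionise through a para-quinone methide under weak acid.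
- Compounds 1, 5, 10, 14 and 24 are taken as catalogue materials.

Step 1
Reactants: 1 2-bromo-4-hydroxy-5-methoxybenzaldehyde
Product: 2 4-(benzyloxy)-2-bromo-5-methoxybenzaldehyde
Conditions: BnBr, K2CO3, DMF, rt
Reagents that add atoms: benzyl bromide, BrCc1ccccc1
Why: Williamson ether synthesis, the phenoxide displacing bromide, masks the ring A phenol for the organometallic steps.

Step 2
Reactants: 2 4-(benzyloxy)-2-bromo-5-methoxybenzaldehyde
Product: 3 [4-(benzyloxy)-2-bromo-5-methoxyphenyl]methanol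
Conditions: NaBH4, MeOH–THF, 0 °C
Reagents that add atoms: none
Why: Borohydride reduction of the aryl aldehyde gives the benzylic alcohol, and aryl bromide and benzyl ether are inert to NaBH4.

Step 3
Reactants: 3 [4-(benzyloxy)-2-bromo-5-methoxyphenyl]methanol
Product: 4 1-(benzyloxy)-5-bromo-4-(bromomethyl)-2-methoxybenzene
Conditions: PBr3, CH2Cl2, 0 °C
Reagents that add atoms: phosphorus tribromide, BrP(Br)Br
Why: PBr3 bromination of a benzylic alcohol through its phosphite ester (SN2); the electron-rich benzylic bromide is used without storage.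

Step 4
Reactants: 5 L-malic acid
Product: 6 2-[(2S,4S)-2-tert-butyl-5-oxo-1,3-dioxolan-4-yl]acetic acid
Conditions: t-BuCHO, TsOH·H2O (cat.), H2SO4 (cat.), pentane, reflux, water separator
Reagents that add atoms: pivalaldehyde, CC(C)(C)C=O
Why: Acetalisation of the alpha-hydroxy acid with pivalaldehyde gives the favoured, crystalline 2,4-cis dioxolanone, so the malic acid centre dictates the new acetal centre (self-regeneration of stereocentres).

Step 5
Reactants: 6 2-[(2S,4S)-2-tert-butyl-5-oxo-1,3-dioxolan-4-yl]acetic acid; 4 1-(benzyloxy)-5-bromo-4-(bromomethyl)-2-methoxybenzene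
Product: 7 2-[(2S,4S)-4-{[4-(benzyloxy)-2-bromo-5-methoxyphenyl]methyl}-2-tert-butyl-5-oxo-1,3-dioxolan-4-yl]acetic acid
Conditions: LiN(SiMe3)2 (2.2 equiv), THF, −78 °C; then 4, −78 to −30 °C; aq. HCl
Reagents that add atoms: none
Why: Dioxolanone alkylation of the dianion (carboxylate plus ring enolate): the benzylic bromide enters trans to the tert-butyl group, so the quaternary carbinol forms with overall retention (new centre S).

Step 6
Reactants: 7 2-[(2S,4S)-4-{[4-(benzyloxy)-2-bromo-5-methoxyphenyl]methyl}-2-tert-butyl-5-oxo-1,3-dioxolan-4-yl]acetic acid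
Product: 8 (2S)-2-{[4-(benzyloxy)-2-bromo-5-methoxyphenyl]methyl}butane-1,2,4-triol
Conditions: LiAlH4, THF, 0 °C to rt
Reagents that add atoms: none
Why: Hydride reduction turns both the acylal-type lactone and the acid into primary alcohols and releases the acetal carbon as neopentyl alcohol, without touching the quaternary centre or, at this temperature, the aryl bromide.

Step 7
Reactants: 8 (2S)-2-{[4-(benzyloxy)-2-bromo-5-methoxyphenyl]methyl}butane-1,2,4-triol
Product: 9 2-[(4S)-4-{[4-(benzyloxy)-2-bromo-5-methoxyphenyl]methyl}-2,2-dimethyl-1,3-dioxolan-4-yl]ethan-1-ol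
Conditions: Me2C(OMe)2, TsOH·H2O (cat.), acetone, rt
Reagents that add atoms: 2,2-dimethoxypropane, COC(C)(C)OC
Why: Thermodynamic transacetalisation gives the five-membered 1,2-acetonide (tertiary and adjacent primary oxygen) rather than the 1,3-dioxane, which would put a ring methyl 1,3-diaxial to a substituent of the quaternary carbon, and leaves the 2-hydroxyethyl arm free.

Step 8
Reactants: 10 4-bromo-2-methoxyphenol
Product: 11 4-bromo-2-iodo-6-methoxyphenol
Conditions: N-iodosuccinimide, TsOH·H2O (10 mol %), MeCN, 0 °C to rt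
Reagents that add atoms: N-iodosuccinimide, O=C1CCC(=O)N1I
Why: Electrophilic aromatic iodination goes ortho to the free phenol because the para position is blocked by bromine, as in the iodination of vanillin.

Step 9
Reactants: 11 4-bromo-2-iodo-6-methoxyphenol
Product: 12 2-(benzyloxy)-5-bromo-1-iodo-3-methoxybenzene
Conditions: BnBr, K2CO3, DMF, rt
Reagents that add atoms: benzyl bromide, BrCc1ccccc1
Why: Williamson ether synthesis masks the ring D phenol.

Step 10
Reactants: 12 2-(benzyloxy)-5-bromo-1-iodo-3-methoxybenzene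
Product: 13 2-[2-(benzyloxy)-5-bromo-3-methoxyphenyl]-4,4,5,5-tetramethyl-1,3,2-dioxaborolane
Conditions: i-PrMgCl·LiCl, THF, −30 °C; then 2-isopropoxy-4,4,5,5-tetramethyl-1,3,2-dioxaborolane, −30 °C to rt; aq. NH4Cl
Reagents that add atoms: 2-isopropoxy-4,4,5,5-tetramethyl-1,3,2-dioxaborolane, CC(C)OB1OC(C)(C)C(C)(C)O1
Why: Iodine–magnesium exchange is far faster than bromine–magnesium exchange, so only the C–I bond is metallated, and the arylmagnesium is trapped by the borate ester.

Step 11
Reactants: 13 2-[2-(benzyloxy)-5-bromo-3-methoxyphenyl]-4,4,5,5-tetramethyl-1,3,2-dioxaborolane; 14 4-hydroxy-3-iodo-5-methoxybenzaldehyde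
Product: 15 3-[2-(benzyloxy)-5-bromo-3-methoxyphenyl]-4-hydroxy-5-methoxybenzaldehyde
Conditions: Pd(PPh3)4 (5 mol %), K2CO3, dioxane–H2O 4:1, 75 °C; then dilute HCl
Reagents that add atoms: none
Why: Suzuki–Miyaura coupling: oxidative addition into the C–I bond of 14 outruns that into the electron-rich C–Br bond of 13, and the phenol is tolerated as its phenoxide, so the biaryl forms with the bromide intact.

Step 12
Reactants: 15 3-[2-(benzyloxy)-5-bromo-3-methoxyphenyl]-4-hydroxy-5-methoxybenzaldehyde
Product: 16 3-[2-(benzyloxy)-5-bromo-3-methoxyphenyl]-4-[(tert-butyldimethylsilyl)oxy]-5-methoxybenzaldehyde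
Conditions: t-BuMe2SiCl, imidazole, DMF, rt to 40 °C
Reagents that add atoms: tert-butyldimethylsilyl chloride, CC(C)(C)[Si](C)(C)Cl
Why: Imidazole-promoted silylation gives a mask for the ring C phenol that survives the aryllithium step and is later removed by fluoride alone.

Step 13
Reactants: 9 2-[(4S)-4-{[4-(benzyloxy)-2-bromo-5-methoxyphenyl]methyl}-2,2-dimethyl-1,3-dioxolan-4-yl]ethan-1-ol; 16 3-[2-(benzyloxy)-5-bromo-3-methoxyphenyl]-4-[(tert-butyldimethylsilyl)oxy]-5-methoxybenzaldehyde
Product: 17 2-[(4S)-4-({4-(benzyloxy)-2-[{3-[2-(benzyloxy)-5-bromo-3-methoxyphenyl]-4-[(tert-butyldimethylsilyl)oxy]-5-methoxyphenyl}(hydroxy)methyl]-5-methoxyphenyl}methyl)-2,2-dimethyl-1,3-dioxolan-4-yl]ethan-1-ol (both carbinol epimers)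
Conditions: 9, n-BuLi (1.05 equiv) then t-BuLi (2.1 equiv), THF, −78 °C; then 16, −78 to −40 °C; H2O
Reagents that add atoms: none
Why: Deprotonation of the alcohol and bromine–lithium exchange give an aryllithium that adds 1,2 to the non-enolisable aldehyde much faster than it exchanges with the aryl bromide of 16; the carbinol centre forms unselectively, which is harmless because step 16 planarises it.

Step 14
Reactants: 17 the diol of step 13
Product: 18 2-[(4S)-4-({4-(benzyloxy)-2-[{3-[2-(benzyloxy)-5-bromo-3-methoxyphenyl]-4-[(tert-butyldimethylsilyl)oxy]-5-methoxyphenyl}(hydroxy)methyl]-5-methoxyphenyl}methyl)-2,2-dimethyl-1,3-dioxolan-4-yl]acetaldehyde (both carbinol epimers)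
Conditions: [Cu(MeCN)4]OTf (5 mol %), 2,2'-bipyridine (5 mol %), TEMPO (5 mol %), N-methylimidazole (10 mol %), MeCN, air, rt
Reagents that add atoms: none
Why: Aerobic copper/TEMPO alcohol oxidation is selective for primary over secondary (even benzylic) alcohols, so only the 2-hydroxyethyl arm is oxidised and the diarylcarbinol is kept.

Step 15
Reactants: 18 the silyl-protected hydroxy aldehyde of step 14
Product: 19 2-[(4S)-4-({4-(benzyloxy)-2-[{3-[2-(benzyloxy)-5-bromo-3-methoxyphenyl]-4-hydroxy-5-methoxyphenyl}(hydroxy)methyl]-5-methoxyphenyl}methyl)-2,2-dimethyl-1,3-dioxolan-4-yl]acetaldehyde (both carbinol epimers)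
Conditions: Bu4NF (1.1 equiv), AcOH (1.2 equiv), THF, 0 °C; used at once
Reagents that add atoms: none
Why: Fluoride-induced desilylation removes the only silyl group, the aryl ether, while the acetic acid buffer protects the beta-alkoxy aldehyde from base.

Step 16
Reactants: 19 the phenolic diarylcarbinol aldehyde of step 15
Product: 21 (1S,2R,3S)-7-(benzyloxy)-1-{3-[2-(benzyloxy)-5-bromo-3-methoxyphenyl]-4-hydroxy-5-methoxyphenyl}-6-methoxy-1,2,3,4-tetrahydronaphthalene-2-carbaldehyde whose C3 carries O and CH2O joined as an isopropylidene acetal (spiro-2,2-dimethyl-1,3-dioxolane, ring oxygen on C3; tetralin numbering), via para-quinone methide aldehyde 20 (not isolated)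
Conditions: (R)-2-{bis[3,5-bis(trifluoromethyl)phenyl][(trimethylsilyl)oxy]methyl}pyrrolidine (20 mol %), CF3CO2H (30 mol %), CH2Cl2, 0 °C to rt
Reagents that add atoms: none
Why: Proposed new method: weak acid dehydrates the para-hydroxy diarylcarbinol (either epimer) to the para-quinone methide 20 or its protonated form, a diarylmethyl cation also stabilised by the C6 methoxy of ring A, while the amine turns the CH2CHO arm into an (E)-enamine whose alpha carbon (C2) adds to C1 and iminium hydrolysis returns the catalyst; the closest known reactions are the intermolecular amine-catalysed alpha-alkylations of aldehydes with diarylmethanols (SN1 type) and with para-quinone methides. Ring B is closed in a 6-(enolexo)-exo-trig mode. C1 should be set by a chair-like transition state with the biaryl pseudo-equatorial and the C3 ketal oxygen axial, a substrate bias reinforced by the (R)-catalyst, whose shielding leaves open the enamine face that gives the (2R)-aldehyde. C2 is set first by the catalyst and, being alpha to the aldehyde, can relax by enamine–iminium exchange to the all-equatorial isomer with CHO trans to both the C1 aryl and the C3 CH2O branch. The step needs facial control at C1 relative to the preset C3 and C–C rather than C–O capture of the electrophile; the six-membered tether, the reversibility of O-capture at C1 and the persistent neutral electrophile should secure these, and the ketal instead of a free beta-hydroxyl blocks retro-aldol cleavage.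

Step 17
Reactants: 21 the tetralin aldehyde of step 16
Product: 22 the corresponding (1S,2S,3S)-2-(hydroxymethyl)tetralin (CHO of 21 reduced to CH2OH; ring C phenol free)
Conditions: NaBH4, MeOH–THF, 0 °C
Reagents that add atoms: none
Why: Borohydride reduction of the aldehyde at 0 °C is faster than enolisation, so the C2 configuration is kept.

Step 18
Reactants: 22 the phenolic primary alcohol of step 17
Product: 23 the bis(benzyl ether) of 22 (benzyl on the ring C phenol and on the C2 CH2OH), (1S,2S,3S)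
Conditions: NaH (2.5 equiv), BnBr (2.4 equiv), Bu4NI (cat.), DMF, 0 °C to rt
Reagents that add atoms: benzyl bromide, BrCc1ccccc1
Why: Williamson benzylation of the phenoxide and the primary alkoxide in one operation; the diarylmethine C1–H is not acidic enough to be touched.

Step 19
Reactants: 24 [4-(benzyloxy)-3-methoxyphenyl]methanol
Product: 25 1-(benzyloxy)-4-(bromomethyl)-2-methoxybenzene
Conditions: PBr3, CH2Cl2, 0 °C
Reagents that add atoms: phosphorus tribromide, BrP(Br)Br
Why: PBr3 bromination of the benzylic alcohol (SN2 on the phosphite ester); the bromide is used fresh.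

Step 20
Reactants: 6 2-[(2S,4S)-2-tert-butyl-5-oxo-1,3-dioxolan-4-yl]acetic acid; 25 1-(benzyloxy)-4-(bromomethyl)-2-methoxybenzene
Product: 26 2-[(2S,4S)-4-{[4-(benzyloxy)-3-methoxyphenyl]methyl}-2-tert-butyl-5-oxo-1,3-dioxolan-4-yl]acetic acid
Conditions: LiN(SiMe3)2 (2.2 equiv), THF, −78 °C; then 25, −78 to −30 °C; aq. HCl
Reagents that add atoms: none
Why: The same dioxolanone alkylation as in step 5, trans to the tert-butyl group, sets the ring E carbinol centre (S) with retention.

Step 21
Reactants: 26 the alkylated dioxolanone acid of step 20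
Product: 27 dimethyl (2S)-2-{[4-(benzyloxy)-3-methoxyphenyl]methyl}-2-hydroxybutanedioate
Conditions: HCl (1.25 M in MeOH), 50 °C
Reagents that add atoms: methanol, CO
Why: Acid-catalysed methanolysis opens the acylal (methyl ester plus pivalaldehyde dimethyl acetal) and Fischer-esterifies the free acid without breaking any bond to the quaternary centre.

Step 22
Reactants: 27 dimethyl (2S)-2-{[4-(benzyloxy)-3-methoxyphenyl]methyl}-2-hydroxybutanedioate
Product: 29 methyl (3S,4S)-4-{[4-(benzyloxy)-3-methoxyphenyl]methyl}-4-hydroxy-5-oxooxolane-3-carboxylate, via hydroxymethylated diester 28 (not isolated)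
Conditions: LiN(i-Pr)2 (2.2 equiv), THF, −78 to −20 °C; CH2O (monomer in THF), −78 °C; AcOH; then DBU (0.2 equiv), CH2Cl2, rt
Reagents that add atoms: formaldehyde, C=O
Why: Fráter–Seebach-type dianion (alkoxide plus C3 ester enolate) aldol with formaldehyde, then lactonisation of the new CH2OH onto the C1 ester (the only five-membered option) and base equilibration at C3, where CO2Me is expected to settle trans to the bulky arylmethyl group and cis to OH, i.e. (3S,4S).

Step 23
Reactants: 29 the lactone ester of step 22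
Product: 31 (3S,4S)-4-{[4-(benzyloxy)-3-methoxyphenyl]methyl}-4-hydroxy-3-(hydroxymethyl)oxolan-2-one, via triol ester 30 (not isolated)
Conditions: BH3·SMe2 (2 equiv), NaBH4 (5 mol %), THF, 0 °C to rt; MeOH; then TsOH·H2O (5 mol %), CH2Cl2, rt
Reagents that add atoms: none
Why: Hydroxyl-directed borane reduction selects the carbonyl alpha to the tertiary OH (the lactone) and spares the methyl ester, and acid then closes the new primary alcohol onto that ester (the only gamma relationship), so the carbonyl moves from one C3 branch to the other and the CH2OH ends cis to the arylmethyl group with no bond to C3 broken.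

Step 24
Reactants: 31 the dihydroxy lactone of step 23
Product: 32 (3S,4S)-4-{[4-(benzyloxy)-3-methoxyphenyl]methyl}-4-[(triethylsilyl)oxy]-3-{[(triethylsilyl)oxy]methyl}oxolan-2-one
Conditions: Et3SiOTf (2.5 equiv), 2,6-lutidine, CH2Cl2, −78 to 0 °C
Reagents that add atoms: triethylsilyl trifluoromethanesulfonate, CC[Si](CC)(CC)OS(=O)(=O)C(F)(F)F
Why: A silyl triflate with a hindered pyridine base silylates both the primary and the tertiary alcohol without epimerising C3.

Step 25
Reactants: 23 the aryl bromide of step 18; 32 the bis-silylated lactone of step 24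
Product: 33 (3S,4S)-2-aryl-4-{[4-(benzyloxy)-3-methoxyphenyl]methyl}-4-[(triethylsilyl)oxy]-3-{[(triethylsilyl)oxy]methyl}oxolan-2-ol, both C2 epimers, the 2-aryl group being ring D of 23 with the bond in place of Br
Conditions: 23, t-BuLi (2.1 equiv), THF, −78 °C; then 32 (1.3 equiv), −78 °C; H2O
Reagents that add atoms: none
Why: Bromine–lithium exchange and 1,2-addition of the aryllithium to the lactone give the hemiketal; the tetrahedral lithium alkoxide is stable at −78 °C, which prevents double addition, and addition outruns enolisation at C3.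

Step 26
Reactants: 33 the hemiketal of step 25
Product: 34 the (2R,3R,4S)-2-aryl-oxolane (H in place of the C2 OH of 33; both silyl ethers, the acetonide and all benzyl ethers retained)
Conditions: Et3SiH (5 equiv), BF3·OEt2 (3 equiv), CH2Cl2–MeCN, −78 to −40 °C
Reagents that add atoms: none
Why: Ionic hydrogenation of a hemiketal: BF3 ionises it to the aryl-stabilised oxocarbenium ion and the silane delivers hydride anti to the C3 CH2OSiEt3 group (pseudo-axial to avoid A1,2 strain with the aryl) and syn to the pseudo-axial C4 silyloxy group (inside attack on the envelope), so aryl, C3 branch and arylmethyl end all cis (C2 = R).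

Step 27
Reactants: 34 the silylated oxolane of step 26
Product: 35 the penta-benzyl ether of the target (both silyl ethers and the acetonide removed)
Conditions: AcOH–THF–H2O 3:1:1, 45 °C
Reagents that add atoms: none
Why: Acid-catalysed hydrolysis removes the two triethylsilyl ethers and the acetonide, while this weak acid should not ionise the still benzyl-protected 2-aryl-oxolane, so C2 of ring E is not epimerised.

Step 28
Reactants: 35 the penta-benzyl ether of step 27
Product: 36 the target, CNP0344108.1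
Conditions: H2 (1 atm), 10% Pd/C, EtOAc–MeOH, rt
Reagents that add atoms: none
Why: Catalytic hydrogenolysis cleaves the five benzyl ethers, and it is stopped at full conversion so that the slower-reacting benzylic C–O bond of the oxolane is kept.

**Compound list**

1 | 2-bromo-4-hydroxy-5-methoxybenzaldehyde | COc1cc(C=O)c(Br)cc1O | starting material
2 | 4-(benzyloxy)-2-bromo-5-methoxybenzaldehyde | COc1cc(C=O)c(Br)cc1OCc1ccccc1 | intermediate
3 | [4-(benzyloxy)-2-bromo-5-methoxyphenyl]methanol | COc1cc(CO)c(Br)cc1OCc1ccccc1 | intermediate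
4 | 1-(benzyloxy)-5-bromo-4-(bromomethyl)-2-methoxybenzene | COc1cc(CBr)c(Br)cc1OCc1ccccc1 | intermediate
5 | L-malic acid | O[C@@H](CC(O)=O)C(O)=O | starting material
6 | 2-[(2S,4S)-2-tert-butyl-5-oxo-1,3-dioxolan-4-yl]acetic acid | CC(C)(C)[C@H]1O[C@@H](CC(O)=O)C(=O)O1 | intermediate
7 | 2-[(2S,4S)-4-{[4-(benzyloxy)-2-bromo-5-methoxyphenyl]methyl}-2-tert-butyl-5-oxo-1,3-dioxolan-4-yl]acetic acid | CC(C)(C)[C@H]1O[C@@](Cc2cc(OC)c(OCc3ccccc3)cc2Br)(CC(O)=O)C(=O)O1 | intermediate
8 | (2S)-2-{[4-(benzyloxy)-2-bromo-5-methoxyphenyl]methyl}butane-1,2,4-triol | O[C@@](Cc1cc(OC)c(OCc2ccccc2)cc1Br)(CCO)CO | intermediate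
9 | 2-[(4S)-4-{[4-(benzyloxy)-2-bromo-5-methoxyphenyl]methyl}-2,2-dimethyl-1,3-dioxolan-4-yl]ethan-1-ol | CC1(C)OC[C@@](CCO)(Cc2cc(OC)c(OCc3ccccc3)cc2Br)O1 | intermediate
10 | 4-bromo-2-methoxyphenol | COc1cc(Br)ccc1O | starting material
11 | 4-bromo-2-iodo-6-methoxyphenol | COc1cc(Br)cc(I)c1O | intermediate
12 | 2-(benzyloxy)-5-bromo-1-iodo-3-methoxybenzene | COc1cc(Br)cc(I)c1OCc1ccccc1 | intermediate
13 | 2-[2-(benzyloxy)-5-bromo-3-methoxyphenyl]-4,4,5,5-tetramethyl-1,3,2-dioxaborolane | COc1cc(Br)cc(B2OC(C)(C)C(C)(C)O2)c1OCc1ccccc1 | intermediate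
14 | 4-hydroxy-3-iodo-5-methoxybenzaldehyde | COc1cc(C=O)cc(I)c1O | starting material
15 | 3-[2-(benzyloxy)-5-bromo-3-methoxyphenyl]-4-hydroxy-5-methoxybenzaldehyde | COc1cc(C=O)cc(-c2cc(Br)cc(OC)c2OCc2ccccc2)c1O | intermediate
16 | 3-[2-(benzyloxy)-5-bromo-3-methoxyphenyl]-4-[(tert-butyldimethylsilyl)oxy]-5-methoxybenzaldehyde | COc1cc(C=O)cc(-c2cc(Br)cc(OC)c2OCc2ccccc2)c1O[Si](C)(C)C(C)(C)C | intermediate
17 | diarylcarbinol primary alcohol (ring C silyl ether, (4S)-acetonide, carbinol epimers) | Brc1cc(OC)c(OCc2ccccc2)c(-c2cc(C(O)c3cc(OCc4ccccc4)c(OC)cc3C[C@]3(CCO)COC(C)(C)O3)cc(OC)c2O[Si](C)(C)C(C)(C)C)c1 | intermediate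
18 | diarylcarbinol aldehyde (ring C silyl ether, carbinol epimers) | Brc1cc(OC)c(OCc2ccccc2)c(-c2cc(C(O)c3cc(OCc4ccccc4)c(OC)cc3C[C@]3(CC=O)COC(C)(C)O3)cc(OC)c2O[Si](C)(C)C(C)(C)C)c1 | intermediate
19 | diarylcarbinol aldehyde with free ring C phenol (precursor of the key step, carbinol epimers) | Brc1cc(OC)c(OCc2ccccc2)c(-c2cc(C(O)c3cc(OCc4ccccc4)c(OC)cc3C[C@]3(CC=O)COC(C)(C)O3)cc(OC)c2O)c1 | intermediate
20 | para-quinone methide aldehyde (4-oxocyclohexa-2,5-dien-1-ylidene at the former carbinol carbon, alkene geometry open) | Brc1cc(OC)c(OCc2ccccc2)c(C2=CC(=Cc3cc(OCc4ccccc4)c(OC)cc3C[C@]3(CC=O)COC(C)(C)O3)C=C(OC)C2=O)c1 | intermediate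
21 | (1S,2R,3S)-tetralin-2-carbaldehyde with spiro acetonide at C3, free ring C phenol, Br on ring D | Brc1cc(OC)c(OCc2ccccc2)c(-c2cc([C@H]3c4cc(OCc5ccccc5)c(OC)cc4C[C@@](OC(C)(C)O6)(C6)[C@@H]3C=O)cc(OC)c2O)c1 | intermediate
22 | (1S,2S,3S)-2-(hydroxymethyl)tetralin, ring C phenol free | Brc1cc(OC)c(OCc2ccccc2)c(-c2cc([C@H]3c4cc(OCc5ccccc5)c(OC)cc4C[C@@](OC(C)(C)O6)(C6)[C@@H]3CO)cc(OC)c2O)c1 | intermediate
23 | (1S,2S,3S)-tetralin aryl bromide, ring C O-benzyl and C2 CH2O-benzyl | Brc1cc(OC)c(OCc2ccccc2)c(-c2cc([C@H]3c4cc(OCc5ccccc5)c(OC)cc4C[C@@](OC(C)(C)O6)(C6)[C@@H]3COCc3ccccc3)cc(OC)c2OCc2ccccc2)c1 | intermediate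
24 | [4-(benzyloxy)-3-methoxyphenyl]methanol | COc1cc(CO)ccc1OCc1ccccc1 | starting material
25 | 1-(benzyloxy)-4-(bromomethyl)-2-methoxybenzene | COc1cc(CBr)ccc1OCc1ccccc1 | intermediate
26 | 2-[(2S,4S)-4-{[4-(benzyloxy)-3-methoxyphenyl]methyl}-2-tert-butyl-5-oxo-1,3-dioxolan-4-yl]acetic acid | CC(C)(C)[C@H]1O[C@@](Cc2ccc(OCc3ccccc3)c(OC)c2)(CC(O)=O)C(=O)O1 | intermediate
27 | dimethyl (2S)-2-{[4-(benzyloxy)-3-methoxyphenyl]methyl}-2-hydroxybutanedioate | COC(=O)C[C@@](O)(Cc1ccc(OCc2ccccc2)c(OC)c1)C(=O)OC | intermediate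
28 | dimethyl (2S)-2-{[4-(benzyloxy)-3-methoxyphenyl]methyl}-2-hydroxy-3-(hydroxymethyl)butanedioate (C3 epimers) | COC(=O)C(CO)[C@@](O)(Cc1ccc(OCc2ccccc2)c(OC)c1)C(=O)OC | intermediate
29 | methyl (3S,4S)-4-{[4-(benzyloxy)-3-methoxyphenyl]methyl}-4-hydroxy-5-oxooxolane-3-carboxylate | COc1cc(C[C@@]2(O)C(=O)OC[C@@H]2C(=O)OC)ccc1OCc1ccccc1 | intermediate
30 | methyl (2S,3S)-3-{[4-(benzyloxy)-3-methoxyphenyl]methyl}-3,4-dihydroxy-2-(hydroxymethyl)butanoate | COC(=O)[C@@H](CO)[C@](O)(CO)Cc1ccc(OCc2ccccc2)c(OC)c1 | intermediate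
31 | (3S,4S)-4-{[4-(benzyloxy)-3-methoxyphenyl]methyl}-4-hydroxy-3-(hydroxymethyl)oxolan-2-one | COc1cc(C[C@@]2(O)COC(=O)[C@H]2CO)ccc1OCc1ccccc1 | intermediate
32 | (3S,4S)-4-{[4-(benzyloxy)-3-methoxyphenyl]methyl}-4-[(triethylsilyl)oxy]-3-{[(triethylsilyl)oxy]methyl}oxolan-2-one | COc1cc(C[C@@]2(O[Si](CC)(CC)CC)COC(=O)[C@H]2CO[Si](CC)(CC)CC)ccc1OCc1ccccc1 | intermediate
33 | hemiketal from 23 and 32, (3S,4S), C2 epimers | COc1cc(C[C@@]2(O[Si](CC)(CC)CC)COC(O)(c3cc(OC)c(OCc8ccccc8)c(-c4cc([C@H]5c6cc(OCc8ccccc8)c(OC)cc6C[C@@](OC(C)(C)O7)(C7)[C@@H]5COCc8ccccc8)cc(OC)c4OCc8ccccc8)c3)[C@H]2CO[Si](CC)(CC)CC)ccc1OCc1ccccc1 | intermediate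
34 | (2R,3R,4S)-2-aryl-oxolane, bis(triethylsilyl) ether, acetonide, five benzyl ethers | COc1cc(C[C@@]2(O[Si](CC)(CC)CC)CO[C@@H](c3cc(OC)c(OCc8ccccc8)c(-c4cc([C@H]5c6cc(OCc8ccccc8)c(OC)cc6C[C@@](OC(C)(C)O7)(C7)[C@@H]5COCc8ccccc8)cc(OC)c4OCc8ccccc8)c3)[C@H]2CO[Si](CC)(CC)CC)ccc1OCc1ccccc1 | intermediate
35 | penta-benzyl ether of the target (three aryl O-benzyl on rings A, C, D, one on ring F, one on the tetralin C2 CH2O) | COc1cc(C[C@@]2(O)CO[C@@H](c3cc(OC)c(OCc8ccccc8)c(-c4cc([C@H]5c6cc(OCc8ccccc8)c(OC)cc6C[C@@](O)(CO)[C@@H]5COCc8ccccc8)cc(OC)c4OCc8ccccc8)c3)[C@H]2CO)ccc1OCc1ccccc1 | intermediate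
36 | CNP0344108.1 | COc1cc(C[C@@]2(O)CO[C@@H](c3cc(OC)c(O)c(-c4cc([C@H]5c6cc(O)c(OC)cc6C[C@@](O)(CO)[C@@H]5CO)cc(OC)c4O)c3)[C@H]2CO)ccc1O | target

**Total step count:** 28.
**Longest linear sequence:** 16 steps (1, 2, 3, 5, 6, 7, 13, 14, 15, 16, 17, 18, 25, 26, 27, 28).

**Steps most likely to fail**

1. Step 16. The enamine may attack the wrong face of the quinone methide relative to C3 (C1 epimer). The beta ketal oxygen may also be lost from the enamine or iminium, or the electrophile may be captured at oxygen or oligomerise. Fallback with known chemistry (Lewis-acid alkylation of a silyl enol ether by a diarylmethyl cation, Mukaiyama type), setting out from 18 and returning at 21: t-BuMe2SiOTf and Et3N in CH2Cl2 should convert the aldehyde into its silyl enol ether and silylate the carbinol, giving the tris-silyl compound F1. BF3·OEt2 at −78 °C should ionise the diarylmethyl silyl ether and let the enol silane close ring B through the same chair, giving the ring C silyl ether of the tetralin aldehyde F2, with C2 equilibrated by a trace of DBU if needed. Buffered Bu4NF then frees the phenol and gives 21.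

2. Step 22. The dianion aldol with formaldehyde may be incomplete or go twice. During equilibration the lactone may open by beta-elimination or retro-aldol, or the trans:cis preference at C3 may be small. Fallback that delivers hydrogen last instead of carbon, setting out from 27 and returning at 32: hydroxyl-directed borane reduction of the alpha-hydroxy ester of 27 and acid lactonisation give (4S)-4-{[4-(benzyloxy)-3-methoxyphenyl]methyl}-4-hydroxyoxolan-2-one F3. LiN(i-Pr)2 (2.2 equiv) and ethyl formate give the 3-(hydroxymethylidene) lactone F4. Et3SiCl and Et3N give the 3-[(triethylsilyloxy)methylidene] lactone F5. Hydrogenation with [Ir(cod)(PCy3)(py)]PF6 should deliver H2 from the face of the tertiary hydroxyl, anti to the arylmethyl group, giving (3S,4S)-4-hydroxy-3-{[(triethylsilyl)oxy]methyl} lactone F6. Et3SiOTf and 2,6-lutidine then give 32.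

3. Step 26. Hydride may be delivered to the wrong face. The silane may also reduce on through the benzylic C–O bond of the new oxolane, or open the acetonide reductively. Fallback by directed hydrogenation, setting out from 33 and returning at 35: mild acid dehydration (pyridinium tosylate, toluene, molecular sieves) gives the 2-aryl-4,5-dihydrofuran F7. Bu4NF removes both silyl groups and gives the dihydrofuran diol F8. Hydrogenation with [Ir(cod)(PCy3)(py)]PF6 should add H2 syn to the tertiary and allylic hydroxyls and anti to the arylmethyl group, giving the all-cis oxolane diol F9. Aqueous acetic acid then removes the acetonide and gives 35.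

**Further compounds**

F1 | step 16 | silyl enol ether of 18 whose diarylcarbinol OH is also a tert-butyldimethylsilyl ether (enol geometry open) | Brc1cc(OC)c(OCc2ccccc2)c(-c2cc(C(O[Si](C)(C)C(C)(C)C)c3cc(OCc4ccccc4)c(OC)cc3C[C@]3(C=CO[Si](C)(C)C(C)(C)C)COC(C)(C)O3)cc(OC)c2O[Si](C)(C)C(C)(C)C)c1
F2 | step 16 | ring C tert-butyldimethylsilyl ether of 21 | Brc1cc(OC)c(OCc2ccccc2)c(-c2cc([C@H]3c4cc(OCc5ccccc5)c(OC)cc4C[C@@](OC(C)(C)O6)(C6)[C@@H]3C=O)cc(OC)c2O[Si](C)(C)C(C)(C)C)c1
F3 | step 22 | (4S)-4-{[4-(benzyloxy)-3-methoxyphenyl]methyl}-4-hydroxyoxolan-2-one | COc1cc(C[C@@]2(O)COC(=O)C2)ccc1OCc1ccccc1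
F4 | step 22 | (4S)-4-{[4-(benzyloxy)-3-methoxyphenyl]methyl}-4-hydroxy-3-(hydroxymethylidene)oxolan-2-one | COc1cc(C[C@@]2(O)COC(=O)C2=CO)ccc1OCc1ccccc1
F5 | step 22 | (4S)-4-{[4-(benzyloxy)-3-methoxyphenyl]methyl}-4-hydroxy-3-{[(triethylsilyl)oxy]methylidene}oxolan-2-one | COc1cc(C[C@@]2(O)COC(=O)C2=CO[Si](CC)(CC)CC)ccc1OCc1ccccc1
F6 | step 22 | (3S,4S)-4-{[4-(benzyloxy)-3-methoxyphenyl]methyl}-4-hydroxy-3-{[(triethylsilyl)oxy]methyl}oxolan-2-one | COc1cc(C[C@@]2(O)COC(=O)[C@H]2CO[Si](CC)(CC)CC)ccc1OCc1ccccc1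
F7 | step 26 | 2-aryl-4,5-dihydrofuran from 33 by loss of water (C2=C3), bis(triethylsilyl) ether | COc1cc(C[C@@]2(O[Si](CC)(CC)CC)COC(c3cc(OC)c(OCc8ccccc8)c(-c4cc([C@H]5c6cc(OCc8ccccc8)c(OC)cc6C[C@@](OC(C)(C)O7)(C7)[C@@H]5COCc8ccccc8)cc(OC)c4OCc8ccccc8)c3)=C2CO[Si](CC)(CC)CC)ccc1OCc1ccccc1
F8 | step 26 | the same dihydrofuran with both silyl groups removed (tertiary and allylic OH free) | COc1cc(C[C@@]2(O)COC(c3cc(OC)c(OCc8ccccc8)c(-c4cc([C@H]5c6cc(OCc8ccccc8)c(OC)cc6C[C@@](OC(C)(C)O7)(C7)[C@@H]5COCc8ccccc8)cc(OC)c4OCc8ccccc8)c3)=C2CO)ccc1OCc1ccccc1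
F9 | step 26 | (2R,3R,4S)-oxolane diol, i.e. 34 without its two triethylsilyl groups | COc1cc(C[C@@]2(O)CO[C@@H](c3cc(OC)c(OCc8ccccc8)c(-c4cc([C@H]5c6cc(OCc8ccccc8)c(OC)cc6C[C@@](OC(C)(C)O7)(C7)[C@@H]5COCc8ccccc8)cc(OC)c4OCc8ccccc8)c3)[C@H]2CO)ccc1OCc1ccccc1
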